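**Retrosynthetic overview**

Ring numbering used here: C1(=O) lies between C2(OMe) and C6(docosyl); then C3(H), C4(=O), C5(CH3).

1. Target 20 ⇐ para-oxidation (C1=O) of phenol 19 ⇐ dehydrogenation of cyclohexenone 14 ⇐ removal of the ester from annulation product 12.
2. 12 ⇐ one-flask Michael addition (C1–C6), Dieckmann closure (C4–C5) and C-methylation (C5–CH3) from dienoate 7, enoate 6 and iodomethane 8. This forms the only ring.
3. Feature the plan rests on: ring atoms C1–C2(OMe)=C3–C4(=O) are the four-carbon chain of a 3-methoxybut-2-enoate with the methoxy group already in place. C6 (with its docosyl chain) and C5 are the β- and α-carbons of a pentacos-2-enoate, and the C5 methyl is an enolate alkylation site.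
4. 6 ⇐ Wittig olefination of tricosanal 4 ⇐ formylation of docosylmagnesium bromide from 1.

Key step: step 3

Remark: the spectator ester of the enoate is tert-butyl, so that it can be removed with anhydrous acid; a halide-mediated dealkoxycarbonylation at 150 °C could also dealkylate the methyl enol ether, which is a vinylogous methyl ester. All chiral intermediates are racemic and the target is achiral.

**Step 1**
Reactants: 1 1-bromodocosane; 2 N-formylpiperidine
Product: 4 tricosanal, via docosylmagnesium bromide 3 (not isolated)
Conditions: Mg, I2 (cat.), THF, 55 °C; then 2, 0 °C → rt; 2 M HCl work-up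
Reagents that add atoms: N-formylpiperidine, O=CN1CCCCC1
Why: Magnesium insertion gives Grignard reagent 3, and its Bouveault-type formylation stops at a magnesium hemiaminal that releases the aldehyde only on acidic work-up, so over-addition should not occur.

**Step 2**
Reactants: 4 tricosanal; 5 tert-butyl (triphenylphosphoranylidene)acetate
Product: 6 tert-butyl (E)-pentacos-2-enoate
Conditions: toluene, 80 °C
Reagents that add atoms: tert-butyl (triphenylphosphoranylidene)acetate, CC(C)(C)OC(=O)C=P(c1ccccc1)(c1ccccc1)c1ccccc1
Why: Wittig olefination with a stabilised ylide should give the (E)-enoate selectively, and the alkene geometry is lost in step 3 in any case.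

**Step 3**
Reactants: 6 tert-butyl (E)-pentacos-2-enoate; 7 methyl (E)-3-methoxybut-2-enoate; 8 iodomethane
Product: 12 tert-butyl 6-docosyl-4-methoxy-1-methyl-2-oxocyclohex-3-ene-1-carboxylate (racemic diastereomer mixture), via lithium dienolate 9 (not isolated), via Michael adduct enolate 10 (not isolated), via cyclic keto ester enolate 11 (not isolated)
Conditions: LiN(i-Pr)2, THF, −78 °C, 7; then 6 in THF, −78 → 0 °C → rt; then DMPU, MeI, 0 °C → rt
Reagents that add atoms: iodomethane, CI
Why: LiN(i-Pr)2 removes a γ-proton of the vinylogous carbonate 7 to give dienolate 9, whose terminal carbon adds in a Michael reaction to the β-carbon of 6 (bond C1–C6); the tert-butyl ester enolate 10 then acylates itself on the methyl ester of the 3-methoxyacrylate unit (Dieckmann condensation, bond C4–C5), the expelled LiOCH3 deprotonates the new β-keto ester to enolate 11, and iodomethane alkylates 11 on carbon (bond C5–CH3). The closest known reaction type is the tandem Michael–Dieckmann annulation of lithium ester dienolates with enoates followed by alkylation of the β-keto ester enolate, and the γ-reactivity parallels the additions of 3-alkoxycrotonate dienolates to aldehydes. The ring closes by 6-exo-trig acylation, which is possible because the (E)-enol ether holds the ester cis to the carbon that has just reacted. Two stereocentres (C5 and C6) form without control and the diastereomer mixture is accepted, since both carbons become sp2 on aromatisation. The step needs γ- over α-attack, 1,4- over 1,2-addition and C- over O-methylation: the β-methoxy dienolate reacts through its terminal carbon, the bulky tert-butyl ester shields the acceptor carbonyl, and the soft lithium β-keto ester enolate with the soft electrophile MeI should favour C–C bond formation. Formation of the stabilised enolate 11 should make the ring closure effectively irreversible.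

**Step 4**
Reactants: 12 tert-butyl 6-docosyl-4-methoxy-1-methyl-2-oxocyclohex-3-ene-1-carboxylate
Product: 14 5-docosyl-3-methoxy-6-methylcyclohex-2-en-1-one (cis/trans mixture), via keto acid 13 (not isolated)
Conditions: CF3CO2H, CH2Cl2, 0 °C → rt; evaporate; toluene, 90 °C; NaHCO3 wash
Reagents that add atoms: none
Why: Acidolysis of the tert-butyl ester with loss of 2-methylpropene, then thermal decarboxylation of the β-keto acid through its cyclic six-membered transition state, should leave the methyl enol ether intact because no water or nucleophile is present; the configuration at the re-formed methine is not controlled and is erased later.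

**Step 5**
Reactants: 14 5-docosyl-3-methoxy-6-methylcyclohex-2-en-1-one
Product: 16 5-docosyl-3-methoxy-6-methyl-6-(phenylselanyl)cyclohex-2-en-1-one, via lithium enolate 15 (not isolated)
Conditions: LiN(i-Pr)2, THF, −78 °C; then PhSeCl, −78 °C
Reagents that add atoms: phenylselenenyl chloride, Cl[Se]c1ccccc1
Why: Kinetic deprotonation of a 3-alkoxycyclohexenone occurs at the α'-carbon (Stork–Danheiser regiochemistry) and the enolate is selenenylated on carbon (Reich selenenylation), selenium expected anti to the neighbouring docosyl group, although the configuration of the new centre does not matter.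

**Step 6**
Reactants: 16 5-docosyl-3-methoxy-6-methyl-6-(phenylselanyl)cyclohex-2-en-1-one
Product: 19 3-docosyl-5-methoxy-2-methylphenol, via selenoxide 17 (not isolated), via dienone 18 (not isolated)
Conditions: mCPBA (1.0 equiv), CH2Cl2, −78 °C; then Et3N, −78 °C → rt
Reagents that add atoms: none
Why: Oxidation to the selenoxide and syn-elimination toward the ring C–H next to the docosyl group (Reich–Sharpless selenoxide elimination) gives a cyclohexa-2,5-dienone that tautomerises to the phenol under Et3N and erases both stereocentres; one equivalent of oxidant, low temperature and the amine should protect the electron-rich phenol from the selenium by-product.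

**Step 7**
Reactants: 19 3-docosyl-5-methoxy-2-methylphenol
Product: 20 3-docosyl-5-methoxy-2-methylcyclohexa-2,5-diene-1,4-dione (CNP0219396.0)
Conditions: (KSO3)2NO (2.5 equiv), aq. KH2PO4, methyltrioctylammonium chloride (cat.), CH2Cl2/H2O, rt
Reagents that add atoms: potassium nitrosodisulfonate, [K+].[K+].[O-]S(=O)(=O)N([O])S(=O)(=O)[O-]
Why: Teuber oxidation: one equivalent of the nitroxide abstracts the phenolic hydrogen, a second couples through oxygen at the unsubstituted para carbon, and loss of HN(SO3K)2 gives the para-quinone; the phase-transfer salt carries the nitroxide dianion to the lipophilic phenol in the organic phase.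

**Compound list**

1 | 1-bromodocosane | CCCCCCCCCCCCCCCCCCCCCCBr | starting material
2 | N-formylpiperidine (piperidine-1-carbaldehyde) | O=CN1CCCCC1 | starting material
3 | docosylmagnesium bromide | CCCCCCCCCCCCCCCCCCCCCC[Mg]Br | intermediate (not isolated)
4 | tricosanal | CCCCCCCCCCCCCCCCCCCCCCC=O | intermediate
5 | tert-butyl (triphenylphosphoranylidene)acetate | CC(C)(C)OC(=O)C=P(c1ccccc1)(c1ccccc1)c1ccccc1 | starting material
6 | tert-butyl (E)-pentacos-2-enoate | CCCCCCCCCCCCCCCCCCCCCC/C=C/C(=O)OC(C)(C)C | intermediate
7 | methyl (E)-3-methoxybut-2-enoate | CO/C(C)=C/C(=O)OC | starting material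
8 | iodomethane | CI | starting material
9 | lithium 1,3-dimethoxybuta-1,3-dien-1-olate (γ-dienolate of 7, enolate geometry not defined) | COC(=C)C=C(OC)O[Li] | intermediate (not isolated)
10 | lithium enolate, at the tert-butyl ester, of 7-tert-butyl 1-methyl (E)-5-docosyl-3-methoxyhept-2-enedioate (racemic) | CO/C(CC(CCCCCCCCCCCCCCCCCCCCCC)C=C(O[Li])OC(C)(C)C)=C/C(=O)OC | intermediate (not isolated)
11 | lithium enolate of tert-butyl 6-docosyl-4-methoxy-2-oxocyclohex-3-ene-1-carboxylate (racemic) | COC1=CC(O[Li])=C(C(=O)OC(C)(C)C)C(CCCCCCCCCCCCCCCCCCCCCC)C1 | intermediate (not isolated)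
12 | tert-butyl 6-docosyl-4-methoxy-1-methyl-2-oxocyclohex-3-ene-1-carboxylate (racemic diastereomer mixture) | COC1=CC(=O)C(C)(C(=O)OC(C)(C)C)C(CCCCCCCCCCCCCCCCCCCCCC)C1 | intermediate
13 | 6-docosyl-4-methoxy-1-methyl-2-oxocyclohex-3-ene-1-carboxylic acid (racemic diastereomer mixture) | COC1=CC(=O)C(C)(C(=O)O)C(CCCCCCCCCCCCCCCCCCCCCC)C1 | intermediate (not isolated)
14 | 5-docosyl-3-methoxy-6-methylcyclohex-2-en-1-one (racemic cis/trans mixture) | COC1=CC(=O)C(C)C(CCCCCCCCCCCCCCCCCCCCCC)C1 | intermediate
15 | lithium 3-docosyl-5-methoxy-2-methylcyclohexa-1,5-dien-1-olate (racemic) | COC1=CC(O[Li])=C(C)C(CCCCCCCCCCCCCCCCCCCCCC)C1 | intermediate (not isolated)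
16 | 5-docosyl-3-methoxy-6-methyl-6-(phenylselanyl)cyclohex-2-en-1-one (racemic, relative configuration not defined) | COC1=CC(=O)C(C)([Se]c2ccccc2)C(CCCCCCCCCCCCCCCCCCCCCC)C1 | intermediate
17 | 5-docosyl-3-methoxy-6-methyl-6-(phenylseleninyl)cyclohex-2-en-1-one (stereoisomer mixture) | COC1=CC(=O)C(C)([Se](=O)c2ccccc2)C(CCCCCCCCCCCCCCCCCCCCCC)C1 | intermediate (not isolated)
18 | 3-docosyl-5-methoxy-2-methylcyclohexa-2,5-dien-1-one | COC1=CC(=O)C(C)=C(CCCCCCCCCCCCCCCCCCCCCC)C1 | intermediate (not isolated)
19 | 3-docosyl-5-methoxy-2-methylphenol | COc1cc(O)c(C)c(CCCCCCCCCCCCCCCCCCCCCC)c1 | intermediate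
20 | 3-docosyl-5-methoxy-2-methylcyclohexa-2,5-diene-1,4-dione | CCCCCCCCCCCCCCCCCCCCCCC1=C(C)C(=O)C=C(OC)C1=O | target

**Totals**

Total step count: 7. Longest linear sequence: 7 steps (1 → 4 → 6 → 12 → 14 → 16 → 19 → 20).

**Steps most likely to fail**

Step 3. The dienolate may react through its α-carbon or at the ester carbonyl, the open-chain Michael adduct may undergo proton transfer instead of ring closure, or the hindered cyclic enolate may methylate slowly or on oxygen. The fallback sets out from aldehyde 4 and comes back at 14, so it also replaces step 4. Wittig olefination of 4 with 1-(triphenylphosphoranylidene)propan-2-one would give (E)-hexacos-3-en-2-one F1. With dimethyl methylmalonate and NaOCH3 in methanol at reflux, conjugate addition would give dimethyl 2-methyl-2-(2-oxohexacosan-4-yl)propanedioate F2, which closes under the same conditions by Claisen condensation of the methyl ketone onto one ester to methyl 6-docosyl-1-methyl-2,4-dioxocyclohexane-1-carboxylate F3. Saponification with aqueous NaOH, then acidification with HCl and heating, would give 5-docosyl-4-methylcyclohexane-1,3-dione F4. Acid-catalysed enol ether formation (CH3OH, TsOH cat.) should take place mainly at the carbonyl remote from the methyl group and give 14; the regioisomer 5-docosyl-3-methoxy-4-methylcyclohex-2-en-1-one F5 would be removed by chromatography. Here the methyl group arrives with the malonate, and the price is a regioselective O-methylation.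

Step 5. Deprotonation may occur at the γ-methylene instead of the hindered α'-methine, or selenenylation at the tertiary carbon may be sluggish; in step 6 the selenium by-product could also attack the electron-rich phenol. The fallback sets out from 14 and comes back at 19 without any enolate or selenium chemistry: heterogeneous catalytic dehydrogenation over Pd/C in refluxing mesitylene under an argon sweep should aromatise the cyclohexenone directly. No new compound is made (F0).

Step 7. Mass transfer between the aqueous radical salt and the waxy phenol may be slow, and radical coupling may occur at the free ortho position instead of the para position, which is flanked by the methoxy group and the docosyl chain. The fallback sets out from 19 and comes back at 20 by the azo route. Coupling of the phenoxide of 19 (NaOH, THF/H2O, 0 °C) with 4-diazoniobenzenesulfonate, expected para to the phenolic oxygen, would give 4-[(E)-(2-docosyl-4-hydroxy-6-methoxy-3-methylphenyl)diazenyl]benzenesulfonic acid F6. Reductive cleavage with Na2S2O4 would give 4-amino-3-docosyl-5-methoxy-2-methylphenol F7. Oxidation with FeCl3 in aqueous HCl/THF would give 3-docosyl-4-imino-5-methoxy-2-methylcyclohexa-2,5-dien-1-one F8, which hydrolyses in the same medium to 20.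

**Further compounds**

F1 | step 3 | (E)-hexacos-3-en-2-one | CCCCCCCCCCCCCCCCCCCCCC/C=C/C(C)=O
F2 | step 3 | dimethyl 2-methyl-2-(2-oxohexacosan-4-yl)propanedioate (racemic) | COC(=O)C(C)(C(=O)OC)C(CC(C)=O)CCCCCCCCCCCCCCCCCCCCCC
F3 | step 3 | methyl 6-docosyl-1-methyl-2,4-dioxocyclohexane-1-carboxylate (racemic diastereomer mixture) | COC(=O)C1(C)C(=O)CC(=O)CC1CCCCCCCCCCCCCCCCCCCCCC
F4 | step 3 | 5-docosyl-4-methylcyclohexane-1,3-dione (racemic cis/trans mixture) | CC1C(=O)CC(=O)CC1CCCCCCCCCCCCCCCCCCCCCC
F5 | step 3 | 5-docosyl-3-methoxy-4-methylcyclohex-2-en-1-one (racemic, by-product) | COC1=CC(=O)CC(CCCCCCCCCCCCCCCCCCCCCC)C1C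
F0 | step 5 | none | none
F6 | step 7 | 4-[(E)-(2-docosyl-4-hydroxy-6-methoxy-3-methylphenyl)diazenyl]benzenesulfonic acid | COc1cc(O)c(C)c(CCCCCCCCCCCCCCCCCCCCCC)c1/N=N/c1ccc(cc1)S(=O)(=O)O
F7 | step 7 | 4-amino-3-docosyl-5-methoxy-2-methylphenol | COc1cc(O)c(C)c(CCCCCCCCCCCCCCCCCCCCCC)c1N
F8 | step 7 | 3-docosyl-4-imino-5-methoxy-2-methylcyclohexa-2,5-dien-1-one | COC1=CC(=O)C(C)=C(CCCCCCCCCCCCCCCCCCCCCC)C1=N
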